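**Assumption:** the target, 5,7,8-trimethoxy-2-(2,3,4,5-tetramethoxyphenyl)-4H-chromen-4-one, has no stereocentre, so no stereocontrol is needed; compounds 1 and 5 are taken as catalogue chemicals.

**Retrosynthetic overview**
1. Last bond: C2–C1' of the flavone. Chromone C2, normally an electrophilic carbon, is used as a carbanion (C2-zinc reagent, a masked acyl anion / β-acylvinyl anion) and joined to the electrophilic C–I carbon of the B-ring iodide.
2. Chromone 4 comes from o-hydroxyacetophenone 1 plus a one-carbon unit (formamide acetal) through an enaminone.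
3. Aryl iodide 7 comes from 1,2,3,4-tetramethoxybenzene by iodination.
4. Ring order: A ring bought; pyranone C ring closed in step 1; B ring bought and attached last.

**Route**

Step 1
Reactants: 1 2'-hydroxy-3',4',6'-trimethoxyacetophenone; 2 N,N-dimethylformamide dimethyl acetal
Product: 4 5,7,8-trimethoxy-4H-chromen-4-one, via enaminone 3 (not isolated)
Conditions: 2 (1.5 equiv), toluene, 100 °C, 3 h; evaporate; conc. HCl, CH2Cl2, 40 °C, 1 h
Reagents that add atoms: N,N-dimethylformamide dimethyl acetal (2), COC(OC)N(C)C
Why: Condensation of the methyl ketone with the formamide acetal gives the (E)-enaminone, and acid-promoted addition–elimination by the ortho phenol (loss of dimethylamine) closes the pyranone ring (enaminone chromone synthesis); no stereocentre is formed.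

Step 2
Reactants: 5 1,2,3,4-tetramethoxybenzene; 6 N-iodosuccinimide
Product: 7 1-iodo-2,3,4,5-tetramethoxybenzene
Conditions: NIS (1.05 equiv), TFA (10 mol %), MeCN, 0 °C to rt, dark
Reagents that add atoms: N-iodosuccinimide (6), O=C1CCC(=O)N1I
Why: Electrophilic aromatic iodination (SEAr) of a very electron-rich arene whose two free positions are equivalent, so only one mono-iodide can form; no stereocentre is formed.

Step 3
Reactants: 4 5,7,8-trimethoxy-4H-chromen-4-one; 7 1-iodo-2,3,4,5-tetramethoxybenzene
Product: 9 5,7,8-trimethoxy-2-(2,3,4,5-tetramethoxyphenyl)-4H-chromen-4-one, via chromon-2-ylzinc chloride 8 (not isolated)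
Conditions: TMPZnCl·LiCl (1.2 equiv, no added Lewis acid), THF, 25 °C, 1 h; then 7 (0.85 equiv), Pd(OAc)2 (3 mol %), SPhos (6 mol %), THF, 50 °C, 12 h
Reagents that add atoms: none
Why: Directed C–H zincation then Negishi cross-coupling: the hindered zinc amide removes the most acidic vinylic proton (C2–H, α to the ring oxygen) without touching the carbonyl, giving an α-alkoxyvinyl/β-acylvinyl zinc reagent (a donor at the carbon that is otherwise the electrophilic terminus of the chromone), which Pd joins to the electrophilic C–I carbon of 7; no stereocentre is formed.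

**Compound list**
1 | 2'-hydroxy-3',4',6'-trimethoxyacetophenone, i.e. 1-(2-hydroxy-3,4,6-trimethoxyphenyl)ethan-1-one | CC(=O)c1c(O)c(OC)c(OC)cc1OC | starting material
2 | N,N-dimethylformamide dimethyl acetal | COC(OC)N(C)C | starting material
3 | (E)-3-(dimethylamino)-1-(2-hydroxy-3,4,6-trimethoxyphenyl)prop-2-en-1-one | CN(C)/C=C/C(=O)c1c(O)c(OC)c(OC)cc1OC | intermediate (not isolated)
4 | 5,7,8-trimethoxy-4H-chromen-4-one | COc1cc(OC)c2c(=O)ccoc2c1OC | intermediate
5 | 1,2,3,4-tetramethoxybenzene | COc1ccc(OC)c(OC)c1OC | starting material
6 | N-iodosuccinimide | O=C1CCC(=O)N1I | starting material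
7 | 1-iodo-2,3,4,5-tetramethoxybenzene | COc1cc(I)c(OC)c(OC)c1OC | intermediate
8 | chloro(5,7,8-trimethoxy-4-oxo-4H-chromen-2-yl)zinc, as its LiCl complex | COc1cc(OC)c2c(=O)cc([Zn]Cl)oc2c1OC | intermediate (not isolated)
9 | 5,7,8-trimethoxy-2-(2,3,4,5-tetramethoxyphenyl)-4H-chromen-4-one (5,7,8,2',3',4',5'-heptamethoxyflavone) | COc1cc(-c2cc(=O)c3c(OC)cc(OC)c(OC)c3o2)c(OC)c(OC)c1OC | target

**Step count**
Total steps: 3. Longest linear sequence: 2 steps (1 → 4 → 9, or 5 → 7 → 9).

**Steps most likely to fail, with fallbacks**

Step 3 (highest risk). Three things can go wrong: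
- Zincation may occur at C3 instead of C2. The peri 5-OMe/C4=O pair, or Lewis-acidic salts binding the carbonyl, could steer the base there and give the isoflavone. The C2 selectivity with Lewis-acid-free TMPZnCl·LiCl is the least certain point of the route; check it by I2 or D2O quench of an aliquot before adding Pd.
- The C2-metal species may ring-open to an ynone phenoxide; zinc rather than lithium is used to suppress this.
- The ortho-methoxy, electron-rich iodide may couple slowly.

Fallback, setting out from 1 and 5 and returning at 9: formylate 5 (Cl2CHOMe, TiCl4, CH2Cl2, 0 °C; the two free positions are equivalent) to 2,3,4,5-tetramethoxybenzaldehyde F1. Condense F1 with 1 (KOH, EtOH, rt, Claisen–Schmidt) to (E)-1-(2-hydroxy-3,4,6-trimethoxyphenyl)-3-(2,3,4,5-tetramethoxyphenyl)prop-2-en-1-one F2. Cyclise oxidatively (cat. I2, DMSO, 130 °C) to 9. This drops the C2-metal nucleophile for an aldol/oxidative oxa-Michael sequence.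

Step 1. The formamide acetal can O-methylate the phenol, or the enaminone may cyclise incompletely with the hindered, hydrogen-bonded phenol.

Fallback, setting out from 1 and returning at 4: Claisen formylation of 1 with ethyl formate (NaH, THF, 0 °C to rt) gives the ring-closed lactol 2-hydroxy-5,7,8-trimethoxychroman-4-one F3 (racemic hemiacetal). Dehydrate it (p-TsOH, toluene, 80 °C) to 4. This uses an ester condensation of the ketone enolate instead of the enaminone.

Step 2. NIS/acid may over-iodinate the arene or oxidise it to a methoxyquinone.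

Fallback, setting out from 5 and returning at 7: directed ortho-lithiation of 5 (n-BuLi, TMEDA, THF, 0 °C) gives (2,3,4,5-tetramethoxyphenyl)lithium F4, which is quenched with I2 at −78 °C to give 7. This is deprotonative metalation instead of electrophilic substitution, so there is no oxidising electrophile in contact with the free arene and only one position is functionalised.

**Further compounds**
F1 | step 3 | 2,3,4,5-tetramethoxybenzaldehyde | COc1cc(C=O)c(OC)c(OC)c1OC
F2 | step 3 | (E)-1-(2-hydroxy-3,4,6-trimethoxyphenyl)-3-(2,3,4,5-tetramethoxyphenyl)prop-2-en-1-one | COc1cc(/C=C/C(=O)c2c(O)c(OC)c(OC)cc2OC)c(OC)c(OC)c1OC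
F3 | step 1 | 2-hydroxy-5,7,8-trimethoxychroman-4-one (racemic lactol) | COc1cc(OC)c2c(c1OC)OC(O)CC2=O
F4 | step 2 | (2,3,4,5-tetramethoxyphenyl)lithium | [Li]c1cc(OC)c(OC)c(OC)c1OC
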